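The γ-butyrolactone is cut at C4–C5 and C2–C3. Ring carbon C4, which bears the guaiacylmethyl group, is flanked by two methylene-level carbons (C5 and C3), so the lactone ring without O1 is a Cs-symmetric 3-benzylcyclobutanone. A [2+2] cycloaddition of dichloroketene, made in the flask, to the allyl group of silylated eugenol forges both bonds in one operation from achiral, acyclic partners. Dechlorination and a catalytic desymmetrising Baeyer–Villiger oxidation then set C4. C3 is relayed from it by trans-alkylation with a dihydrobenzofuranylmethyl bromide whose two centres come from an Evans aldol and an acid-mediated ring closure. Global desilylation ends the route.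

Key step: step 2

Remark: methyl 4-hydroxy-3-iodo-5-methoxybenzoate (methyl 5-iodovanillate) is taken as a catalogue compound. TBS = tert-butyldimethylsilyl, MOM = methoxymethyl.

Step 1
Reactants: 1 eugenol (4-allyl-2-methoxyphenol)
Product: 2 tert-butyl(4-allyl-2-methoxyphenoxy)dimethylsilane
Conditions: TBSCl, imidazole, DMF, rt
Reagents that add atoms: tert-butyldimethylsilyl chloride, CC(C)(C)[Si](C)(C)Cl
Why: Imidazole-promoted silyl ether formation masks the only acidic group with a protecting group that tolerates zinc, peracid and lithium amide conditions and is removed by fluoride at the end.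

Step 2
Reactants: 2 tert-butyl(4-allyl-2-methoxyphenoxy)dimethylsilane; 3 trichloroacetyl chloride
Product: 5 rac-3-[4-(TBSO)-3-methoxybenzyl]-2,2-dichlorocyclobutan-1-one, via dichloroketene 4 (not isolated)
Conditions: Zn–Cu couple, POCl3, Et2O, 35 °C
Reagents that add atoms: none
Why: Zinc dechlorinates 3 to the strongly electrophilic dichloroketene 4, which adds to the unactivated terminal C=C of 2 in a concerted, asynchronous thermal [π2s+π2a] cycloaddition; the closest known type is the classical ketene–alkene [2+2] route to cyclobutanones. The four-membered ring is closed by the cycloaddition itself, both ring bonds forming in one intermolecular [2+2] event with no separate cyclisation. The step needs regioselectivity, and the monosubstituted alkene secures it: its terminal CH2 bonds to the electrophilic carbonyl carbon while the partial positive charge sits on the internal carbon, which bonds to CCl2, so the new bonds are C(=O)–CH2 and CCl2–CH(CH2Ar), the later lactone C2–C3 and C4–C5 bonds. The one new stereocentre (ring C3, the later lactone C4) forms as a racemate under no control, which is harmless because step 3 turns it into the prochiral centre of a Cs-symmetric ketone whose two α-CH2 groups are equivalent until the oxygen atom is inserted. Chemoselectivity over Friedel–Crafts acylation of the electron-rich silyloxyarene is secured by the much faster cycloaddition and by POCl3, which sequesters ZnCl2.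

Step 3
Reactants: 5 rac-3-[4-(TBSO)-3-methoxybenzyl]-2,2-dichlorocyclobutan-1-one
Product: 6 3-[4-(TBSO)-3-methoxybenzyl]cyclobutan-1-one
Conditions: Zn dust, AcOH, 60 °C
Reagents that add atoms: none
Why: Zinc in acetic acid removes both α-chlorine atoms through zinc enolates (reductive dehalogenation of an α,α-dihalo ketone), which erases the racemic stereocentre and leaves a Cs-symmetric ketone with two enantiotopic α-methylene groups.

Step 4
Reactants: 6 3-[4-(TBSO)-3-methoxybenzyl]cyclobutan-1-one
Product: 7 (4R)-4-[4-(TBSO)-3-methoxybenzyl]oxolan-2-one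
Conditions: Sc(OTf)3 (5 mol%), chiral N,N'-dioxide bis-anilide ligand (5 mol%), m-CPBA, EtOAc, −20 °C
Reagents that add atoms: m-chloroperbenzoic acid, OOC(=O)c1cccc(Cl)c1
Why: In this catalytic asymmetric Baeyer–Villiger desymmetrisation the chiral Sc(OTf)3–N,N'-dioxide complex holds ketone and peracid in the Criegee adduct so that only one of the two enantiotopic α-methylene groups migrates to oxygen, which sets the single stereocentre of 7 as R by catalyst control (the ligand antipode that delivers the R lactone is the one used).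

Step 5
Reactants: 8 vanillin
Product: 9 3-methoxy-4-(methoxymethoxy)benzaldehyde
Conditions: MOMCl, i-Pr2NEt, CH2Cl2, 0 °C → rt
Reagents that add atoms: chloromethyl methyl ether, COCCl
Why: O-Alkylation of the phenol with the chloromethyl ether (Williamson-type acetal formation) gives an aldehyde partner whose phenol is masked by a group that survives boron enolate chemistry and falls off under the acid of step 12.

Step 6
Reactants: 10 methyl 4-hydroxy-3-iodo-5-methoxybenzoate
Product: 11 methyl 3-iodo-5-methoxy-4-(methoxymethoxy)benzoate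
Conditions: MOMCl, i-Pr2NEt, CH2Cl2, 0 °C → rt
Reagents that add atoms: chloromethyl methyl ether, COCCl
Why: The same Williamson-type O-alkylation masks the phenol ortho to iodine so that it cannot quench the zinc enolate or the boron triflate and is unveiled exactly when ring closure is wanted.

Step 7
Reactants: 11 methyl 3-iodo-5-methoxy-4-(methoxymethoxy)benzoate; 12 benzyl bromoacetate
Product: 14 methyl 3-[2-(benzyloxy)-2-oxoethyl]-5-methoxy-4-(methoxymethoxy)benzoate, via Reformatsky reagent 13 (not isolated)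
Conditions: Zn dust (Me3SiCl-activated), THF, 40 °C; then 11, Pd(dba)2 (2 mol%), P(t-Bu)3 (2 mol%), THF, rt → 50 °C
Reagents that add atoms: none
Why: Zinc insertion into 12 gives Reformatsky reagent 13, whose cross-coupling with the aryl iodide under zerovalent palladium catalysis (Negishi-type α-arylation of a zinc ester enolate) builds the arylacetate under conditions mild enough to spare the methyl benzoate and the acetal.

Step 8
Reactants: 14 methyl 3-[2-(benzyloxy)-2-oxoethyl]-5-methoxy-4-(methoxymethoxy)benzoate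
Product: 15 2-[3-methoxy-5-(methoxycarbonyl)-2-(methoxymethoxy)phenyl]acetic acid
Conditions: H2 (1 atm), Pd/C, EtOAc, rt
Reagents that add atoms: none
Why: Hydrogenolysis of the benzyl ester over palladium frees the acetic acid under neutral conditions that leave the methyl ester and the acid-labile MOM ether untouched.

Step 9
Reactants: 15 2-[3-methoxy-5-(methoxycarbonyl)-2-(methoxymethoxy)phenyl]acetic acid; 16 (4S)-4-benzyl-1,3-oxazolidin-2-one
Product: 18 methyl 3-{2-[(4S)-4-benzyl-2-oxo-1,3-oxazolidin-3-yl]-2-oxoethyl}-5-methoxy-4-(methoxymethoxy)benzoate, via mixed pivalic anhydride 17 (not isolated)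
Conditions: PivCl, Et3N, THF, −20 °C; then LiCl, 16, −20 °C → rt
Reagents that add atoms: none
Why: Activation as the mixed pivalic anhydride and LiCl-assisted N-acylation of the oxazolidinone (standard attachment of an Evans auxiliary) proceeds at the less hindered arylacetyl carbonyl and installs the group that will control the benzylic stereocentre.

Step 10
Reactants: 18 methyl 3-{2-[(4S)-4-benzyl-2-oxo-1,3-oxazolidin-3-yl]-2-oxoethyl}-5-methoxy-4-(methoxymethoxy)benzoate; 9 3-methoxy-4-(methoxymethoxy)benzaldehyde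
Product: 21 methyl 3-{(2S,3S)-1-[(4S)-4-benzyl-2-oxo-1,3-oxazolidin-3-yl]-3-hydroxy-3-[3-methoxy-4-(methoxymethoxy)phenyl]-1-oxopropan-2-yl}-5-methoxy-4-(methoxymethoxy)benzoate, via boron enolate 19 (not isolated), via boron aldolate 20 (not isolated)
Conditions: Bu2BOTf, i-Pr2NEt, CH2Cl2, −78 → 0 °C; then 9, −78 → 0 °C; then pH 7 buffer, MeOH, 30% H2O2, 0 °C
Reagents that add atoms: none
Why: Soft enolisation gives the Z boron enolate 19, which adds to 9 through a closed chair transition state on the enolate face away from the benzyl group of the dipole-opposed oxazolidinone (Evans syn-aldol reaction), so the auxiliary sets the aryl-bearing α-carbon as S (the later C3 of the dihydrobenzofuran) and the carbinol carbon as S.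

Step 11
Reactants: 21 the syn-aldol adduct
Product: 22 methyl 3-{(1S,2R)-1,3-dihydroxy-1-[3-methoxy-4-(methoxymethoxy)phenyl]propan-2-yl}-5-methoxy-4-(methoxymethoxy)benzoate
Conditions: LiBH4, MeOH (1.5 equiv), THF, 0 °C
Reagents that add atoms: none
Why: LiBH4 reduces the activated exocyclic imide carbonyl far faster than the electron-rich methyl benzoate (reductive cleavage of an N-acyloxazolidinone), which turns the acyl carbon into the future hydroxymethyl group without touching either stereocentre and returns the auxiliary.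

Step 12
Reactants: 22 the bis-MOM 1,3-diol
Product: 24 methyl (2S,3R)-2-(4-hydroxy-3-methoxyphenyl)-3-(hydroxymethyl)-7-methoxy-2,3-dihydro-1-benzofuran-5-carboxylate, via bisphenol triol 23 (not isolated)
Conditions: conc. aq. HCl (3 equiv), MeOH, 50 °C
Reagents that add atoms: none
Why: Acid removes both MOM acetals and ionises the 4-hydroxybenzylic alcohol to a quinone-methide-type cation that the neighbouring phenol captures in a 5-exo ring closure (acid-mediated cyclodehydration), and because this closure is reversible the fixed C3 centre places the aryl group trans under thermodynamic control, which makes C2 S whatever the carbinol configuration of 22.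

Step 13
Reactants: 24 the phenol–alcohol dihydrobenzofuran ester
Product: 25 methyl (2S,3R)-2-[4-(TBSO)-3-methoxyphenyl]-3-[(TBSO)methyl]-7-methoxy-2,3-dihydro-1-benzofuran-5-carboxylate
Conditions: TBSCl (2.5 equiv), imidazole, DMF, rt
Reagents that add atoms: tert-butyldimethylsilyl chloride, CC(C)(C)[Si](C)(C)Cl
Why: Imidazole-promoted silylation of the phenol and the primary alcohol in one operation masks both hydroxyl groups for the hydride, bromination and enolate steps with groups that leave together at the end.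

Step 14
Reactants: 25 the bis-TBS ester
Product: 26 {(2S,3R)-2-[4-(TBSO)-3-methoxyphenyl]-3-[(TBSO)methyl]-7-methoxy-2,3-dihydro-1-benzofuran-5-yl}methanol
Conditions: i-Bu2AlH (2.5 equiv), CH2Cl2, −78 → 0 °C; aq. potassium sodium tartrate
Reagents that add atoms: none
Why: i-Bu2AlH reduces the aromatic methyl ester to the benzylic alcohol (ester-to-alcohol hydride reduction) at low temperature without affecting the silyl ethers or the dihydrofuran ring.

Step 15
Reactants: 26 the benzylic alcohol
Product: 27 (2S,3R)-5-(bromomethyl)-2-[4-(TBSO)-3-methoxyphenyl]-3-[(TBSO)methyl]-7-methoxy-2,3-dihydro-1-benzofuran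
Conditions: CBr4, PPh3, 2,6-lutidine, CH2Cl2, 0 °C; used at once
Reagents that add atoms: carbon tetrabromide, BrC(Br)(Br)Br
Why: The Appel reaction converts the primary benzylic alcohol into the bromide through an alkoxyphosphonium ion under neutral conditions that keep the silyl ethers and the electron-rich benzylic positions intact.

Step 16
Reactants: 7 (4R)-4-[4-(TBSO)-3-methoxybenzyl]oxolan-2-one; 27 the benzylic bromide
Product: 29 (3R,4R)-4-[4-(TBSO)-3-methoxybenzyl]-3-({(2S,3R)-2-[4-(TBSO)-3-methoxyphenyl]-3-[(TBSO)methyl]-7-methoxy-2,3-dihydro-1-benzofuran-5-yl}methyl)oxolan-2-one, via lithium enolate 28 (not isolated)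
Conditions: LiN(SiMe3)2, THF, −78 °C; then 27, DMPU, −78 → −30 °C
Reagents that add atoms: none
Why: Lithium enolate 28 is alkylated by the reactive benzylic bromide on the face anti to the C4 substituent (diastereoselective alkylation of a β-substituted γ-butyrolactone enolate), so C3 is set as R by substrate control and the trans-3,4-disubstituted lactone results.

Step 17
Reactants: 29 the tris-TBS ether
Product: 30 isolappaol A
Conditions: Bu4NF (3.5 equiv), AcOH (3.5 equiv), THF, 0 °C → rt
Reagents that add atoms: none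
Why: Fluoride cleaves the two aryl silyl ethers and the alkyl silyl ether (desilylation), and the acetic acid buffer keeps the medium from opening the lactone or epimerising C3.

Compound list
1 | eugenol (4-allyl-2-methoxyphenol) | C=CCc1ccc(O)c(OC)c1 | starting material
2 | tert-butyl(4-allyl-2-methoxyphenoxy)dimethylsilane | C=CCc1ccc(O[Si](C)(C)C(C)(C)C)c(OC)c1 | intermediate
3 | trichloroacetyl chloride | ClC(=O)C(Cl)(Cl)Cl | starting material
4 | dichloroketene | O=C=C(Cl)Cl | intermediate (not isolated)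
5 | rac-3-[4-(TBSO)-3-methoxybenzyl]-2,2-dichlorocyclobutan-1-one | O=C1CC(Cc2ccc(O[Si](C)(C)C(C)(C)C)c(OC)c2)C1(Cl)Cl | intermediate
6 | 3-[4-(TBSO)-3-methoxybenzyl]cyclobutan-1-one | O=C1CC(Cc2ccc(O[Si](C)(C)C(C)(C)C)c(OC)c2)C1 | intermediate
7 | (4R)-4-[4-(TBSO)-3-methoxybenzyl]oxolan-2-one | COc1cc(C[C@H]2COC(=O)C2)ccc1O[Si](C)(C)C(C)(C)C | intermediate
8 | vanillin | COc1cc(C=O)ccc1O | starting material
9 | 3-methoxy-4-(methoxymethoxy)benzaldehyde | COCOc1ccc(C=O)cc1OC | intermediate
10 | methyl 4-hydroxy-3-iodo-5-methoxybenzoate | COC(=O)c1cc(I)c(O)c(OC)c1 | starting material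
11 | methyl 3-iodo-5-methoxy-4-(methoxymethoxy)benzoate | COC(=O)c1cc(I)c(OCOC)c(OC)c1 | intermediate
12 | benzyl bromoacetate | BrCC(=O)OCc1ccccc1 | starting material
13 | bromo[2-(benzyloxy)-2-oxoethyl]zinc (Reformatsky reagent) | Br[Zn]CC(=O)OCc1ccccc1 | intermediate (not isolated)
14 | methyl 3-[2-(benzyloxy)-2-oxoethyl]-5-methoxy-4-(methoxymethoxy)benzoate | COC(=O)c1cc(CC(=O)OCc2ccccc2)c(OCOC)c(OC)c1 | intermediate
15 | 2-[3-methoxy-5-(methoxycarbonyl)-2-(methoxymethoxy)phenyl]acetic acid | COC(=O)c1cc(CC(=O)O)c(OCOC)c(OC)c1 | intermediate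
16 | (4S)-4-benzyl-1,3-oxazolidin-2-one | O=C1N[C@@H](Cc2ccccc2)CO1 | starting material
17 | mixed anhydride of 15 and pivalic acid | COC(=O)c1cc(CC(=O)OC(=O)C(C)(C)C)c(OCOC)c(OC)c1 | intermediate (not isolated)
18 | methyl 3-{2-[(4S)-4-benzyl-2-oxo-1,3-oxazolidin-3-yl]-2-oxoethyl}-5-methoxy-4-(methoxymethoxy)benzoate | COC(=O)c1cc(CC(=O)N2[C@@H](Cc3ccccc3)COC2=O)c(OCOC)c(OC)c1 | intermediate
19 | (Z)-dibutylboron enolate of 18 | CCCCB(CCCC)O/C(=C\c1cc(C(=O)OC)cc(OC)c1OCOC)N1[C@@H](Cc2ccccc2)COC1=O | intermediate (not isolated)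
20 | O-dibutylboryl aldolate of 21 | O=C(N1[C@@H](Cc2ccccc2)COC1=O)[C@@H](c1cc(C(=O)OC)cc(OC)c1OCOC)[C@H](OB(CCCC)CCCC)c1ccc(OCOC)c(OC)c1 | intermediate (not isolated)
21 | methyl 3-{(2S,3S)-1-[(4S)-4-benzyl-2-oxo-1,3-oxazolidin-3-yl]-3-hydroxy-3-[3-methoxy-4-(methoxymethoxy)phenyl]-1-oxopropan-2-yl}-5-methoxy-4-(methoxymethoxy)benzoate | O=C(N1[C@@H](Cc2ccccc2)COC1=O)[C@@H](c1cc(C(=O)OC)cc(OC)c1OCOC)[C@H](O)c1ccc(OCOC)c(OC)c1 | intermediate
22 | methyl 3-{(1S,2R)-1,3-dihydroxy-1-[3-methoxy-4-(methoxymethoxy)phenyl]propan-2-yl}-5-methoxy-4-(methoxymethoxy)benzoate | COC(=O)c1cc([C@H](CO)[C@H](O)c2ccc(OCOC)c(OC)c2)c(OCOC)c(OC)c1 | intermediate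
23 | methyl 3-[(1S,2R)-1,3-dihydroxy-1-(4-hydroxy-3-methoxyphenyl)propan-2-yl]-4-hydroxy-5-methoxybenzoate | COC(=O)c1cc([C@H](CO)[C@H](O)c2ccc(O)c(OC)c2)c(O)c(OC)c1 | intermediate (not isolated)
24 | methyl (2S,3R)-2-(4-hydroxy-3-methoxyphenyl)-3-(hydroxymethyl)-7-methoxy-2,3-dihydro-1-benzofuran-5-carboxylate | COC(=O)c1cc(OC)c2c(c1)[C@H](CO)[C@@H](c1ccc(O)c(OC)c1)O2 | intermediate
25 | methyl (2S,3R)-2-[4-(TBSO)-3-methoxyphenyl]-3-[(TBSO)methyl]-7-methoxy-2,3-dihydro-1-benzofuran-5-carboxylate | COC(=O)c1cc(OC)c2c(c1)[C@H](CO[Si](C)(C)C(C)(C)C)[C@@H](c1ccc(O[Si](C)(C)C(C)(C)C)c(OC)c1)O2 | intermediate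
26 | {(2S,3R)-2-[4-(TBSO)-3-methoxyphenyl]-3-[(TBSO)methyl]-7-methoxy-2,3-dihydro-1-benzofuran-5-yl}methanol | OCc1cc(OC)c2c(c1)[C@H](CO[Si](C)(C)C(C)(C)C)[C@@H](c1ccc(O[Si](C)(C)C(C)(C)C)c(OC)c1)O2 | intermediate
27 | (2S,3R)-5-(bromomethyl)-2-[4-(TBSO)-3-methoxyphenyl]-3-[(TBSO)methyl]-7-methoxy-2,3-dihydro-1-benzofuran | BrCc1cc(OC)c2c(c1)[C@H](CO[Si](C)(C)C(C)(C)C)[C@@H](c1ccc(O[Si](C)(C)C(C)(C)C)c(OC)c1)O2 | intermediate
28 | lithium enolate of 7 | COc1cc(C[C@H]2COC(O[Li])=C2)ccc1O[Si](C)(C)C(C)(C)C | intermediate (not isolated)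
29 | (3R,4R)-4-[4-(TBSO)-3-methoxybenzyl]-3-({(2S,3R)-2-[4-(TBSO)-3-methoxyphenyl]-3-[(TBSO)methyl]-7-methoxy-2,3-dihydro-1-benzofuran-5-yl}methyl)oxolan-2-one | COc1cc(C[C@H]2COC(=O)[C@@H]2Cc2cc(OC)c3c(c2)[C@H](CO[Si](C)(C)C(C)(C)C)[C@@H](c2ccc(O[Si](C)(C)C(C)(C)C)c(OC)c2)O3)ccc1O[Si](C)(C)C(C)(C)C | intermediate
30 | isolappaol A, (3R,4R)-4-(4-hydroxy-3-methoxybenzyl)-3-{[(2S,3R)-2-(4-hydroxy-3-methoxyphenyl)-3-(hydroxymethyl)-7-methoxy-2,3-dihydro-1-benzofuran-5-yl]methyl}oxolan-2-one | COc1cc(C[C@H]2COC(=O)[C@@H]2Cc2cc(OC)c3c(c2)[C@H](CO)[C@@H](c2ccc(O)c(OC)c2)O3)ccc1O | target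

Total step count: 17.
Longest linear sequence: 12 steps (steps 6 to 17, from 10).

Steps most likely to fail

Step 4. The catalyst may discriminate poorly between the two enantiotopic migrating methylene groups of a 3-benzyl (rather than 3-aryl) cyclobutanone, so that the lactone forms with insufficient enantiomeric purity. Fallback by resolution instead of catalysis: from 6, an uncatalysed Baeyer–Villiger oxidation (m-CPBA, NaHCO3, CH2Cl2) would give racemic 4-[4-(TBSO)-3-methoxybenzyl]oxolan-2-one F1. Aminolysis with (S)-1-phenylethylamine (AlMe3, CH2Cl2) and separation of the two diastereomeric hydroxy amides by chromatography or crystallisation would give (3R)-3-[4-(TBSO)-3-methoxybenzyl]-4-hydroxy-N-[(1S)-1-phenylethyl]butanamide F2. Acid-induced relactonisation (p-TsOH, toluene, 100 °C) would expel the amine and come back to the route at 7.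

Step 11. The α-aryl β-hydroxy imide may fragment by retro-aldol cleavage under the basic hydride conditions, and the benzoate may be partly over-reduced. Fallback by closing the ring before the auxiliary is removed: from 21, acid (CF3CO2H, wet CH2Cl2, 0 °C → rt) would remove both MOM groups and close the dihydrofuran ring trans to give methyl (2S,3S)-3-{[(4S)-4-benzyl-2-oxo-1,3-oxazolidin-3-yl]carbonyl}-2-(4-hydroxy-3-methoxyphenyl)-7-methoxy-2,3-dihydro-1-benzofuran-5-carboxylate F3. Its former aldol oxygen is now a ring ether, so retro-aldol cleavage is no longer possible. Reductive cleavage of the imide (LiBH4, THF–H2O, 0 °C) would then come back to the route at 24.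

Step 16. The very electron-rich benzylic bromide may ionise and self-condense before C-alkylation, and proton transfer between product and enolate may lead to double alkylation. Fallback by aldol addition and deoxygenation instead of alkylation: from 26, oxidation (MnO2, CH2Cl2) would give (2S,3R)-2-[4-(TBSO)-3-methoxyphenyl]-3-[(TBSO)methyl]-7-methoxy-2,3-dihydro-1-benzofuran-5-carbaldehyde F4. Addition of lithium enolate 28 (from 7, LiN(SiMe3)2, THF, −78 °C) would give, anti to the C4 substituent, the aldol adduct (3S,4R)-3-{hydroxy[(2S,3R)-2-[4-(TBSO)-3-methoxyphenyl]-3-[(TBSO)methyl]-7-methoxy-2,3-dihydro-1-benzofuran-5-yl]methyl}-4-[4-(TBSO)-3-methoxybenzyl]oxolan-2-one F5 as a mixture at the carbinol carbon. 1,1'-Thiocarbonyldiimidazole (DMAP, CH2Cl2) would convert it into the O-(imidazol-1-ylthiocarbonyl) derivative F6. Barton–McCombie deoxygenation of the benzylic C–O bond (Bu3SnH, AIBN, toluene, 90 °C) would come back to the route at 29.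

Further compounds
F1 | step 4 | rac-4-[4-(TBSO)-3-methoxybenzyl]oxolan-2-one | COc1cc(CC2COC(=O)C2)ccc1O[Si](C)(C)C(C)(C)C
F2 | step 4 | (3R)-3-[4-(TBSO)-3-methoxybenzyl]-4-hydroxy-N-[(1S)-1-phenylethyl]butanamide | COc1cc(C[C@@H](CO)CC(=O)N[C@@H](C)c2ccccc2)ccc1O[Si](C)(C)C(C)(C)C
F3 | step 11 | methyl (2S,3S)-3-{[(4S)-4-benzyl-2-oxo-1,3-oxazolidin-3-yl]carbonyl}-2-(4-hydroxy-3-methoxyphenyl)-7-methoxy-2,3-dihydro-1-benzofuran-5-carboxylate | COC(=O)c1cc(OC)c2c(c1)[C@H](C(=O)N1[C@@H](Cc3ccccc3)COC1=O)[C@@H](c1ccc(O)c(OC)c1)O2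
F4 | step 16 | (2S,3R)-2-[4-(TBSO)-3-methoxyphenyl]-3-[(TBSO)methyl]-7-methoxy-2,3-dihydro-1-benzofuran-5-carbaldehyde | O=Cc1cc(OC)c2c(c1)[C@H](CO[Si](C)(C)C(C)(C)C)[C@@H](c1ccc(O[Si](C)(C)C(C)(C)C)c(OC)c1)O2
F5 | step 16 | (3S,4R)-3-{hydroxy[(2S,3R)-2-[4-(TBSO)-3-methoxyphenyl]-3-[(TBSO)methyl]-7-methoxy-2,3-dihydro-1-benzofuran-5-yl]methyl}-4-[4-(TBSO)-3-methoxybenzyl]oxolan-2-one (carbinol epimers) | COc1cc(C[C@H]2COC(=O)[C@@H]2C(O)c2cc(OC)c3c(c2)[C@H](CO[Si](C)(C)C(C)(C)C)[C@@H](c2ccc(O[Si](C)(C)C(C)(C)C)c(OC)c2)O3)ccc1O[Si](C)(C)C(C)(C)C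
F6 | step 16 | O-(imidazol-1-ylthiocarbonyl) derivative of F5 | COc1cc(C[C@H]2COC(=O)[C@@H]2C(OC(=S)n2ccnc2)c2cc(OC)c3c(c2)[C@H](CO[Si](C)(C)C(C)(C)C)[C@@H](c2ccc(O[Si](C)(C)C(C)(C)C)c(OC)c2)O3)ccc1O[Si](C)(C)C(C)(C)C
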